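(The numbers in the tables are calculated on assumed constants, and the scatter is random.)

Molar, not percent of charge, is the unit to watch at this bench. Three flasks of substrate stand ready, and each stops at 4.0 min.

| flask | substrate | remark | time |
|---|---|---|---|
| elm | 0.13 M | run made earlier |  |
| birch | 0.76 M | run made earlier |  |
| east | 0.12 M |  | 4.0 min |
| north-west | 0.25 M |  | 4.0 min |
| south | 0.50 M |  | 4.0 min |

- elm (time / min: target / %, substrate / %): 0.333: 22.4, 70.5; 0.500: 25.5, 65.0; 0.667: 27.6, 60.6; 1.00: 27.7, 56.8; 1.50: 27.1, 53.0; 2.50: 25.7, 50.7; 4.00: 24.8, 48.3
- birch (time / min: target / %, substrate / %): 0.500: 32.1, 60.5; 1.00: 45.6, 41.6; 1.50: 52.4, 33.1; 2.50: 57.7, 26.6; 3.00: 58.8, 26.8; 4.00: 60.7, 25.9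

(standard deviation of a reading: 0.5 percentage points)

- what is said of target includes crystals
- crystals is a solid; its amount is given per volume of the solution
- candidate steps: substrate <-> target; substrate <-> isomer of the product A; substrate <-> isomer of the product B; target <-> isomer of the product C; crystals <-> target
- the concentration of target that is asked is that of its free form alone
- "hardly changes" means that all values lie within two and a half points (for a concentration: within two and a half percent of the largest)

1. [target] (only what is free in solution) at the end for east, north-west, south, in this order
2. the shape of the row from first to last (rises all the way / rises, then falls / hardly changes / falls all the way / falls, then rises)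

Soon after the start, each flask will hold mostly substrate and target. In elm their ratio read 0.511 at 1.50 min and 0.513 at 4.00 min, so the two are taken to stand in balance.

Leave the stop time alone: elm target slid from 27.7% at 1.00 min to 24.8% at 4.00 min. A target percent counts crystals too, so in a flask that holds crystals it is not read as free target.

This note's own reckoning carries one quantity, the saturation charge: the substrate charge at which free target reaches the solubility at the stop time.

ratio in elm = 24.8% / 48.3% = 0.513

ceiling (the solubility), from birch = 0.513 × 25.9% × 0.76 M = 0.101 M

saturation charge = 0.101 M / 24.8% = 0.408 M

Elm's target at 4.00 min read 0.0322 M, less than that ceiling, so that reading is taken as free target. Below the saturation charge, free target is taken as 24.8% of the charge: 0.0298 M in east and 0.0620 M in north-west. South, at 0.124 M before any crystals form, has more than the ceiling, so it is expected to stand at 0.101 M over crystals.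

The forecast gives 0.03 M, 0.062 M and 0.1 M, a row that rises all the way, saying of south that “crystals form and free target is pinned” there.

The flasks give 0.0306 M, 0.0637 M and 0.0990 M, a row that rises all the way, and the forecast agrees within its margin.

    substrate ⇌ target (K = 0.520, k = 0.0210 s⁻¹)
    substrate ⇌ isomer of the product A (K = 0.200, k = 0.00340 s⁻¹)
    substrate ⇌ isomer of the product B (K = 25.0, k = 3.50 × 10⁻⁴ s⁻¹)
    target ⇌ isomer of the product C (K = 0.440, k = 0.00710 s⁻¹)
    crystals ⇌ target, rate k5*(cs5 - [target]) while solid is left; crystals form when [target] > cs5 (solubility = 0.0990 M, k = 1.40 s⁻¹)

In east, 88% of the turnover from substrate to target up to 4.0 min lay behind by 0.800 min, and 88% of that from target to isomer of the product C by 2.00 min, while crystals stood at 0%. South, charged at 0.50 M, more than the saturation charge of 0.408 M, already held 21.2% crystals at 2.00 min and 22.0% at 4.00 min, whereas north-west, charged at 0.25 M, less than that charge, held 0% crystals at 4.00 min.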